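**Plan**

- Cuts: C7–C8 (α-sulfinyl carbanion + aldehyde, sulfur removed afterwards), C6′–C7′ (Sonogashira), the alkyne carbon C7′ (one-carbon homologation of an aldehyde), and one of the two C1–CH3 bonds of the left ring (1,4-methylation). C8–C8′, with its four methyls and seven E double bonds, is bought as crocetin dialdehyde, so no C=C bond is made.
- Feature used: the left ring C1–C6 carries oxygen on C3 and C6 across the C4=C5 bond. It is therefore the p-quinol of a 3,5-dimethylphenol that has taken up one methyl at C1. C6 is its only stereocentre, and it is stereogenic only because C1 (CMe2) and C5 (CMe=) differ by that methyl.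
- Forward, left ring: 4-methoxy-2,6-dimethylphenol is dearomatised to the quinone monoketal, (R)-TolS(O)CH2Li adds to give a prochiral 3,5-dimethyl-p-quinol, and sulfoxide-directed methyl transfer from AlMe3 to one of its two ring arms sets C6 and the gem-dimethyl carbon in one step.
- The same sulfinylmethyl carbon (C7) is then the nucleophile that joins the ring to C8 of a C30 aldehyde. Oxidation at C8 and reductive loss of sulfur leave the aldol C6(OH)–C7H2–C8(=O); the C7/C8 epimers converge.
- Right half: the enol triflate of silylated (4R,6R)-actinol (C3′ from the chiral pool, the α-methyl centre erased) is coupled with the terminal enyne from mono-homologation of crocetin dialdehyde. One acid step at the end frees the C3 ketone and the C3′ alcohol.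

Key step: step 3

Remark (locants): carotenoid numbering is used: C1–C6 left ring, C7–C15 and C15′–C7′ chain, C1′–C6′ right ring.
Remark (assumption on step 3): the arm selected follows the chelate model given in that step, by which the (R)-sulfoxide leads to the (S)-carbinol; should the other arm react, (S)-methyl p-tolyl sulfoxide is used in step 2 and nothing else changes.
Remark (assumption on supply): 4-methoxy-2,6-dimethylphenol, (R)-methyl p-tolyl sulfoxide, (4R,6R)-actinol and all-E crocetin dialdehyde are taken as purchasable.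

**Route**

Step 1
Reactants: 1 4-methoxy-2,6-dimethylphenol
Product: 2 4,4-dimethoxy-2,6-dimethylcyclohexa-2,5-dien-1-one
Conditions: PhI(OAc)2 (1.1 equiv), MeOH, 0 °C → rt
Reagents that add atoms: methanol, CO
Why: Oxidative dearomatisation of a p-alkoxyphenol by iodine(III) in methanol (quinone monoketal formation) is general and leaves the free carbonyl between the two methyl-bearing carbons, where the next nucleophile has to add; no stereocentre is formed.

Step 2
Reactants: 2 4,4-dimethoxy-2,6-dimethylcyclohexa-2,5-dien-1-one; 3 (R)-methyl p-tolyl sulfoxide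
Product: 5 4-hydroxy-3,5-dimethyl-4-{[(R)-4-methylbenzenesulfinyl]methyl}cyclohexa-2,5-dien-1-one, via ketal carbinol 4 (not isolated)
Conditions: 3 (1.1 equiv), LDA (1.1 equiv), THF, −78 °C; 2, −78 °C; aq. NH4Cl; then oxalic acid (cat.), THF–H2O, rt
Reagents that add atoms: water, O
Why: 1,2-Addition of an α-sulfinyl carbanion to the quinone monoketal carbonyl, then mild acid hydrolysis of the dimethyl ketal, is the standard entry to 4-(sulfinylmethyl)-p-quinols; the sulfur centre is configurationally stable here and the carbinol carbon of 5 is not yet stereogenic because its two ring arms are identical.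

Step 3
Reactants: 5 4-hydroxy-3,5-dimethyl-4-{[(R)-4-methylbenzenesulfinyl]methyl}cyclohexa-2,5-dien-1-one
Product: 8 (4S)-4-hydroxy-3,5,5-trimethyl-4-{[(R)-4-methylbenzenesulfinyl]methyl}cyclohex-2-en-1-one, via dimethylaluminium alkoxide 6 (not isolated), via aluminium dienolate 7 (not isolated)
Conditions: AlMe3 (4 equiv, 2 M in toluene), CH2Cl2, −78 → 0 °C; aq. Rochelle salt
Reagents that add atoms: trimethylaluminium, C[Al](C)C
Why: Proposed new method: AlMe3 metalates the carbinol of 5 (loss of methane) to alkoxide 6, in which the sulfinyl oxygen chelates aluminium in a six-membered chair with p-tolyl equatorial; a second AlMe3, held on the remaining lone pair of the alkoxide oxygen, then lies over one of the two enone arms only and hands a methyl group to its β-carbon through a cyclic transition state, which gives the cross-conjugated dienolate 7 (inert to further addition) and, on protonation, 8. The closest known reaction type is the sulfoxide-directed 1,4-addition of AlMe3 to 4-hydroxy-4-(sulfinylmethyl)cyclohexa-2,5-dienones with unsubstituted β-carbons, which takes place on one arm only and from the oxygen face; new here is transfer to a β-methyl-bearing carbon, so that a quaternary C(CH3)2 centre arises next to the carbinol, a bond type that trialkylaluminiums otherwise form on 3-methylcyclohexenones under copper catalysis. No ring is closed. The one new stereocentre is the carbinol carbon (future C6): it becomes stereogenic because its two ring neighbours now differ by one methyl, and its configuration is decided solely by which arm is methylated, i.e. by the (R)-sulfur centre through the chelate, the face of attack being irrelevant because the new carbon carries two methyls. The step needs arm selectivity, 1,4- over 1,2-addition and mono-addition; the chiral chelate secures the first, intramolecular delivery from the oxygen-bound aluminium the second (it also offsets the hindrance at the fully substituted β-carbon), and enolate formation the third. Since the auxiliary is enantiopure, product from the wrong arm is a diastereomer of 8 and is removed by crystallisation or chromatography, so the enantiomeric purity of C6 does not depend on perfect selectivity.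

Step 4
Reactants: 8 (4S)-4-hydroxy-3,5,5-trimethyl-4-{[(R)-4-methylbenzenesulfinyl]methyl}cyclohex-2-en-1-one
Product: 9 (8S)-7,9,9-trimethyl-8-{[(R)-4-methylbenzenesulfinyl]methyl}-1,4-dioxaspiro[4.5]dec-6-en-8-ol
Conditions: (TMSOCH2)2 (3 equiv), TMSOTf (5 mol%), CH2Cl2, −78 → 0 °C; pyridine, aq. NaHCO3
Reagents that add atoms: 1,2-bis(trimethylsilyloxy)ethane, C[Si](C)(C)OCCO[Si](C)(C)C
Why: Silyl triflate-catalysed ketalisation under aprotic, cold conditions turns the enone into its dioxolane without moving the C=C bond or ionising the tertiary allylic alcohol, and so removes the only acidic and electrophilic site that would interfere with the carbanion chemistry of step 9; no stereocentre is touched.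

Step 5
Reactants: 10 (4R,6R)-4-hydroxy-2,2,6-trimethylcyclohexan-1-one (actinol)
Product: 11 (4R,6R)-2,2,6-trimethyl-4-(triethylsilyloxy)cyclohexan-1-one
Conditions: TESCl (1.2 equiv), imidazole, DMF, 0 °C → rt
Reagents that add atoms: chlorotriethylsilane, CC[Si](Cl)(CC)CC
Why: Routine silylation of a secondary alcohol gives an ether that survives LDA, Pd/Cu/amine, MnO2 and Al(Hg) and falls off in the final acid step; both stereocentres are untouched.

Step 6
Reactants: 11 (4R,6R)-2,2,6-trimethyl-4-(triethylsilyloxy)cyclohexan-1-one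
Product: 12 (4R)-2,6,6-trimethyl-4-(triethylsilyloxy)cyclohex-1-en-1-yl trifluoromethanesulfonate
Conditions: LDA (1.2 equiv), THF, −78 → 0 °C; PhNTf2 (1.2 equiv), 0 °C → rt; aq. NH4Cl
Reagents that add atoms: N-phenylbis(trifluoromethanesulfonimide), O=S(=O)(N(c1ccccc1)S(=O)(=O)C(F)(F)F)C(F)(F)F
Why: Enol triflate formation is regiodefined because the ketone has a single α-hydrogen, so only the tetrasubstituted enol triflate can form; the α-methyl stereocentre is erased on purpose and the silyloxy carbon (future C3′, R) is not involved.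

Step 7
Reactants: 13 crocetin dialdehyde, (2E,4E,6E,8E,10E,12E,14E)-2,6,11,15-tetramethylhexadeca-2,4,6,8,10,12,14-heptaenedial
Product: 14 (2E,4E,6E,8E,10E,12E,14E)-2,6,11,15-tetramethylheptadeca-2,4,6,8,10,12,14-heptaen-16-ynal
Conditions: Ohira–Bestmann reagent (1.0 equiv), K2CO3 (2 equiv), MeOH–THF, 0 °C → rt, dark; unreacted 13 recycled
Reagents that add atoms: dimethyl (1-diazo-2-oxopropyl)phosphonate, CC(=O)C(=[N+]=[N-])P(=O)(OC)OC
Why: Seyferth–Gilbert homologation with the Ohira–Bestmann reagent converts one of the two equivalent α-methyl enal ends into the terminal alkyne (C8′≡C7′) under mild carbonate conditions that leave the other aldehyde and the all-E polyene alone, mono-reaction being favoured by the limiting reagent and by the lower electrophilicity of the remaining aldehyde once one acceptor group is gone; no stereocentre is formed.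

Step 8
Reactants: 12 (4R)-2,6,6-trimethyl-4-(triethylsilyloxy)cyclohex-1-en-1-yl trifluoromethanesulfonate; 14 (2E,4E,6E,8E,10E,12E,14E)-2,6,11,15-tetramethylheptadeca-2,4,6,8,10,12,14-heptaen-16-ynal
Product: 15 (2E,4E,6E,8E,10E,12E,14E)-2,6,11,15-tetramethyl-17-[(4R)-2,6,6-trimethyl-4-(triethylsilyloxy)cyclohex-1-en-1-yl]heptadeca-2,4,6,8,10,12,14-heptaen-16-ynal
Conditions: Pd(PPh3)4 (5 mol%), CuI (10 mol%), Et3N, DMF (degassed), rt → 40 °C, dark
Reagents that add atoms: none
Why: Sonogashira coupling of a cyclohexenyl triflate with a terminal enyne forms the C6′–C7′ bond without touching the aldehyde or any existing double-bond geometry, and no stereocentre is formed or disturbed.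

Step 9
Reactants: 9 (8S)-7,9,9-trimethyl-8-{[(R)-4-methylbenzenesulfinyl]methyl}-1,4-dioxaspiro[4.5]dec-6-en-8-ol; 15 (2E,4E,6E,8E,10E,12E,14E)-2,6,11,15-tetramethyl-17-[(4R)-2,6,6-trimethyl-4-(triethylsilyloxy)cyclohex-1-en-1-yl]heptadeca-2,4,6,8,10,12,14-heptaen-16-ynal
Product: 16 (3E,5E,7E,9E,11E,13E,15E)-1-[(8S)-8-hydroxy-7,9,9-trimethyl-1,4-dioxaspiro[4.5]dec-6-en-8-yl]-3,7,12,16-tetramethyl-1-[(R)-4-methylbenzenesulfinyl]-18-[(4R)-2,6,6-trimethyl-4-(triethylsilyloxy)cyclohex-1-en-1-yl]octadeca-3,5,7,9,11,13,15-heptaen-17-yn-2-ol (epimers at chain C1 and C2, i.e. C7 and C8)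
Conditions: 9 (1.3 equiv), LDA (2.05 equiv per 9), THF, −78 °C; 15, −78 °C; aq. NH4Cl at −78 °C
Reagents that add atoms: none
Why: The alkoxide/α-sulfinyl dianion of the β-hydroxy sulfoxide adds 1,2 to the enal (sulfinyl carbanion addition to an aldehyde) and, being an oxido-carbanion, cannot β-eliminate; the two new stereocentres at C7 and C8 form without control and are both erased in steps 10 and 11, so all epimers converge.

Step 10
Reactants: 16 β,β′-dihydroxy sulfoxide (epimer mixture)
Product: 17 (3E,5E,7E,9E,11E,13E,15E)-1-[(8S)-8-hydroxy-7,9,9-trimethyl-1,4-dioxaspiro[4.5]dec-6-en-8-yl]-3,7,12,16-tetramethyl-1-[(R)-4-methylbenzenesulfinyl]-18-[(4R)-2,6,6-trimethyl-4-(triethylsilyloxy)cyclohex-1-en-1-yl]octadeca-3,5,7,9,11,13,15-heptaen-17-yn-2-one (epimers at C7)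
Conditions: activated MnO2 (20 equiv), CH2Cl2, rt, dark
Reagents that add atoms: none
Why: MnO2 oxidises only the allylic (polyenylic) secondary alcohol at C8 to the conjugated ketone and leaves the tertiary alcohol, sulfoxide, silyl ether, ketal and alkyne alone; the C8 stereocentre disappears.

Step 11
Reactants: 17 β-keto sulfoxide (epimers at C7)
Product: 18 (3E,5E,7E,9E,11E,13E,15E)-1-[(8S)-8-hydroxy-7,9,9-trimethyl-1,4-dioxaspiro[4.5]dec-6-en-8-yl]-3,7,12,16-tetramethyl-18-[(4R)-2,6,6-trimethyl-4-(triethylsilyloxy)cyclohex-1-en-1-yl]octadeca-3,5,7,9,11,13,15-heptaen-17-yn-2-one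
Conditions: Al(Hg), THF–H2O (9:1), 0 °C, dark
Reagents that add atoms: none
Why: Reductive desulfurisation of a β-keto sulfoxide by aluminium amalgam (electron transfer to the ketone, loss of arenesulfenate from the α-carbon, protonation of the enolate) leaves the C7 methylene of the aldol and removes the auxiliary; the C7 stereocentre disappears and C6 is not involved.

Step 12
Reactants: 18 ketal- and silyl-protected carotenoid
Product: 19 (4S)-4-hydroxy-4-{(3E,5E,7E,9E,11E,13E,15E)-18-[(4R)-4-hydroxy-2,6,6-trimethylcyclohex-1-en-1-yl]-3,7,12,16-tetramethyl-2-oxooctadeca-3,5,7,9,11,13,15-heptaen-17-yn-1-yl}-3,5,5-trimethylcyclohex-2-en-1-one (CNP0252913.1)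
Conditions: 1 M aq. HCl–THF (1:5), 0 °C → rt, dark, argon
Reagents that add atoms: water, O
Why: Acid hydrolysis cleaves the enone dioxolane and the triethylsilyl ether in one operation, and because no base is present the tertiary β-hydroxy ketone is not exposed to retro-aldol cleavage; no stereocentre is affected.

**Compound list**

1 | 4-methoxy-2,6-dimethylphenol | COc1cc(C)c(O)c(C)c1 | starting material
2 | 4,4-dimethoxy-2,6-dimethylcyclohexa-2,5-dien-1-one | COC1(OC)C=C(C)C(=O)C(C)=C1 | intermediate
3 | (R)-methyl p-tolyl sulfoxide | C[S@@](=O)c1ccc(C)cc1 | starting material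
4 | 4,4-dimethoxy-2,6-dimethyl-1-{[(R)-4-methylbenzenesulfinyl]methyl}cyclohexa-2,5-dien-1-ol (not isolated) | COC1(OC)C=C(C)C(O)(C[S@@](=O)c2ccc(C)cc2)C(C)=C1 | intermediate
5 | 4-hydroxy-3,5-dimethyl-4-{[(R)-4-methylbenzenesulfinyl]methyl}cyclohexa-2,5-dien-1-one | CC1=CC(=O)C=C(C)C1(O)C[S@@](=O)c1ccc(C)cc1 | intermediate
6 | O-dimethylaluminium alkoxide of 5 (not isolated) | CC1=CC(=O)C=C(C)C1(O[Al](C)C)C[S@@](=O)c1ccc(C)cc1 | intermediate
7 | bis(dimethylaluminium) alkoxide-dienolate, carbinol carbon configured as in 8 (not isolated) | CC1=CC(O[Al](C)C)=CC(C)(C)[C@@]1(O[Al](C)C)C[S@@](=O)c1ccc(C)cc1 | intermediate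
8 | (4S)-4-hydroxy-3,5,5-trimethyl-4-{[(R)-4-methylbenzenesulfinyl]methyl}cyclohex-2-en-1-one | CC1=CC(=O)CC(C)(C)[C@@]1(O)C[S@@](=O)c1ccc(C)cc1 | intermediate
9 | (8S)-7,9,9-trimethyl-8-{[(R)-4-methylbenzenesulfinyl]methyl}-1,4-dioxaspiro[4.5]dec-6-en-8-ol | CC1=CC2(OCCO2)CC(C)(C)[C@@]1(O)C[S@@](=O)c1ccc(C)cc1 | intermediate
10 | (4R,6R)-4-hydroxy-2,2,6-trimethylcyclohexan-1-one (actinol) | C[C@@H]1C[C@@H](O)CC(C)(C)C1=O | starting material
11 | (4R,6R)-2,2,6-trimethyl-4-(triethylsilyloxy)cyclohexan-1-one | C[C@@H]1C[C@@H](O[Si](CC)(CC)CC)CC(C)(C)C1=O | intermediate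
12 | (4R)-2,6,6-trimethyl-4-(triethylsilyloxy)cyclohex-1-en-1-yl trifluoromethanesulfonate | FC(F)(F)S(=O)(=O)OC1=C(C)C[C@@H](O[Si](CC)(CC)CC)CC1(C)C | intermediate
13 | crocetin dialdehyde, (2E,4E,6E,8E,10E,12E,14E)-2,6,11,15-tetramethylhexadeca-2,4,6,8,10,12,14-heptaenedial | O=C/C(C)=C/C=C/C(C)=C/C=C/C=C(C)/C=C/C=C(C)/C=O | starting material
14 | (2E,4E,6E,8E,10E,12E,14E)-2,6,11,15-tetramethylheptadeca-2,4,6,8,10,12,14-heptaen-16-ynal | O=C/C(C)=C/C=C/C(C)=C/C=C/C=C(C)/C=C/C=C(\C)C#C | intermediate
15 | (2E,4E,6E,8E,10E,12E,14E)-2,6,11,15-tetramethyl-17-[(4R)-2,6,6-trimethyl-4-(triethylsilyloxy)cyclohex-1-en-1-yl]heptadeca-2,4,6,8,10,12,14-heptaen-16-ynal | O=C/C(C)=C/C=C/C(C)=C/C=C/C=C(C)/C=C/C=C(\C)C#CC1=C(C)C[C@@H](O[Si](CC)(CC)CC)CC1(C)C | intermediate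
16 | β,β′-dihydroxy sulfoxide (octadecaheptaenyn-2-ol of step 9; epimers at C7 and C8) | CC1=CC2(OCCO2)CC(C)(C)[C@@]1(O)C([S@@](=O)c1ccc(C)cc1)C(O)/C(C)=C/C=C/C(C)=C/C=C/C=C(C)/C=C/C=C(\C)C#CC1=C(C)C[C@@H](O[Si](CC)(CC)CC)CC1(C)C | intermediate
17 | β-keto sulfoxide (octadecaheptaenyn-2-one of step 10; epimers at C7) | CC1=CC2(OCCO2)CC(C)(C)[C@@]1(O)C([S@@](=O)c1ccc(C)cc1)C(=O)/C(C)=C/C=C/C(C)=C/C=C/C=C(C)/C=C/C=C(\C)C#CC1=C(C)C[C@@H](O[Si](CC)(CC)CC)CC1(C)C | intermediate
18 | (3E,5E,7E,9E,11E,13E,15E)-1-[(8S)-8-hydroxy-7,9,9-trimethyl-1,4-dioxaspiro[4.5]dec-6-en-8-yl]-3,7,12,16-tetramethyl-18-[(4R)-2,6,6-trimethyl-4-(triethylsilyloxy)cyclohex-1-en-1-yl]octadeca-3,5,7,9,11,13,15-heptaen-17-yn-2-one | CC1=CC2(OCCO2)CC(C)(C)[C@@]1(O)CC(=O)/C(C)=C/C=C/C(C)=C/C=C/C=C(C)/C=C/C=C(\C)C#CC1=C(C)C[C@@H](O[Si](CC)(CC)CC)CC1(C)C | intermediate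
19 | (4S)-4-hydroxy-4-{(3E,5E,7E,9E,11E,13E,15E)-18-[(4R)-4-hydroxy-2,6,6-trimethylcyclohex-1-en-1-yl]-3,7,12,16-tetramethyl-2-oxooctadeca-3,5,7,9,11,13,15-heptaen-17-yn-1-yl}-3,5,5-trimethylcyclohex-2-en-1-one | CC1=CC(=O)CC(C)(C)[C@@]1(O)CC(=O)/C(C)=C/C=C/C(C)=C/C=C/C=C(C)/C=C/C=C(\C)C#CC1=C(C)C[C@@H](O)CC1(C)C | target

**Count**

Total steps: 12. Longest linear sequence: 8 (steps 1, 2, 3, 4, 9, 10, 11, 12).

**Steps most likely to fail, with fallbacks**

1. Step 3 (the step that carries the label "Proposed new method:"). Methyl transfer to the fully substituted β-carbon beside the carbinol may be too slow, so that 1,2-addition to the dienone carbonyl or undirected intermolecular addition with loss of arm selectivity takes over. The fallback uses known chemistry only; it sets out from 3 and comes back to the route at 9. Commercial 2,6,6-trimethylcyclohex-2-ene-1,4-dione F1 is ketalised at its less hindered C4 carbonyl (ethylene glycol, TsOH, benzene, reflux) to 7,9,9-trimethyl-1,4-dioxaspiro[4.5]dec-6-en-8-one F2. Lithiated 3 (LDA, THF, −78 °C) adds to the remaining ketone without useful facial control and gives 9 together with its carbinol epimer, the (8R)-hydroxy sulfoxide F3. The two are diastereomers and are separated by chromatography or crystallisation, so the sulfoxide serves as a covalently bound resolving group instead of a directing group. No more than half of the material can reach 9 this way.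

2. Step 7. Both ends of the symmetrical dialdehyde may be homologated, or methanol may add in conjugate fashion to the enal before the diazoalkene forms. The fallback sets out from 12 and comes back at 15, building the chain outward from the ring instead of desymmetrising a dialdehyde. Sonogashira coupling of 12 with commercial (2E)-3-methylpent-2-en-4-yn-1-ol F4 gives the C15 allylic alcohol F5. PPh3·HBr in CH2Cl2 converts it into the C15 phosphonium bromide F6. Wittig reaction (NaOMe) with an excess of commercial 2,7-dimethylocta-2,4,6-trienedial F7 gives the C25 aldehyde F8. A second Wittig reaction with the C5 acetal salt [(2E)-3-(5,5-dimethyl-1,3-dioxan-2-yl)but-2-en-1-yl]triphenylphosphonium chloride F9 gives the C30 acetal F10, which is hydrolysed with aqueous oxalic acid to 15. The two new disubstituted C=C bonds are equilibrated to E by warming.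

3. Step 11. Electron transfer into the long polyenone may go on past C–S cleavage (over-reduction of the chromophore) or scramble double-bond geometry. The fallback sets out from 16 and comes back at 18, removing sulfur without a reductant and before the ketone exists. Heating 16 in toluene at 80–100 °C with CaCO3 and trimethyl phosphite (sulfenic acid trap) brings about thermal syn-elimination of the sulfoxide. C6 carries no hydrogen, so the only β-hydrogen is the carbinol C8–H, and the elimination gives the C7=C8 enol F11, which tautomerises to 18. Steps 10 and 11 are bypassed.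

**Further compounds**

F1 | step 3 | 2,6,6-trimethylcyclohex-2-ene-1,4-dione (4-oxoisophorone) | CC1=CC(=O)CC(C)(C)C1=O
F2 | step 3 | 7,9,9-trimethyl-1,4-dioxaspiro[4.5]dec-6-en-8-one | CC1=CC2(OCCO2)CC(C)(C)C1=O
F3 | step 3 | (8R)-7,9,9-trimethyl-8-{[(R)-4-methylbenzenesulfinyl]methyl}-1,4-dioxaspiro[4.5]dec-6-en-8-ol | CC1=CC2(OCCO2)CC(C)(C)[C@]1(O)C[S@@](=O)c1ccc(C)cc1
F4 | step 7 | (2E)-3-methylpent-2-en-4-yn-1-ol | C#C/C(C)=C/CO
F5 | step 7 | (2E)-3-methyl-5-[(4R)-2,6,6-trimethyl-4-(triethylsilyloxy)cyclohex-1-en-1-yl]pent-2-en-4-yn-1-ol | OC/C=C(\C)C#CC1=C(C)C[C@@H](O[Si](CC)(CC)CC)CC1(C)C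
F6 | step 7 | {(2E)-3-methyl-5-[(4R)-2,6,6-trimethyl-4-(triethylsilyloxy)cyclohex-1-en-1-yl]pent-2-en-4-yn-1-yl}triphenylphosphonium bromide | [Br-].C(/C=C(\C)C#CC1=C(C)C[C@@H](O[Si](CC)(CC)CC)CC1(C)C)[P+](c1ccccc1)(c1ccccc1)c1ccccc1
F7 | step 7 | (2E,4E,6E)-2,7-dimethylocta-2,4,6-trienedial | O=C/C(C)=C/C=C/C=C(C)/C=O
F8 | step 7 | (2E,4E,6E,8E,10E)-2,7,11-trimethyl-13-[(4R)-2,6,6-trimethyl-4-(triethylsilyloxy)cyclohex-1-en-1-yl]trideca-2,4,6,8,10-pentaen-12-ynal | O=C/C(C)=C/C=C/C=C(C)/C=C/C=C(\C)C#CC1=C(C)C[C@@H](O[Si](CC)(CC)CC)CC1(C)C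
F9 | step 7 | [(2E)-3-(5,5-dimethyl-1,3-dioxan-2-yl)but-2-en-1-yl]triphenylphosphonium chloride | [Cl-].C/C(=C\C[P+](c1ccccc1)(c1ccccc1)c1ccccc1)C1OCC(C)(C)CO1
F10 | step 7 | 5,5-dimethyl-1,3-dioxan-2-yl acetal of 15 | CC1(C)COC(OC1)/C(C)=C/C=C/C(C)=C/C=C/C=C(C)/C=C/C=C(\C)C#CC1=C(C)C[C@@H](O[Si](CC)(CC)CC)CC1(C)C
F11 | step 11 | C7=C8 enol of 18 | CC1=CC2(OCCO2)CC(C)(C)[C@@]1(O)C=C(O)/C(C)=C/C=C/C(C)=C/C=C/C=C(C)/C=C/C=C(\C)C#CC1=C(C)C[C@@H](O[Si](CC)(CC)CC)CC1(C)C
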